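The data were generated by integration with made-up constants; noise was put on by code.

I carry one constant through this flask, and the last spring reading gives it as 3.02: the logarithm of the share of left-handed substrate remaining over the logarithm of the share of right-handed substrate remaining, the selectivity factor.

| flask | left-handed substrate | right-handed substrate | partner | free catalyst | racemization catalyst | remark | time |
|---|---|---|---|---|---|---|---|
| noon | 0.50 M | 0.50 M | 1 M | 12 mM | 6.7 mM | run made earlier |  |
| summer | 0.50 M | 0.50 M | 1 M | 12 mM | 15 mM | run made earlier |  |
| spring | 0.50 M | 0.50 M | 2 M | 12 mM | 10 mM | run made earlier |  |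
| flask | 0.50 M | 0.50 M | 1.00 M | 12 mM | 10 mM |  | 2.5 min |

- noon (time / s: left-handed product / %, right-handed product / %): 12.0: 2.9, 1.3; 25.0: 5.8, 1.7; 40.0: 8.1, 2.4; 50.0: 9.9, 3.5; 60.0: 11.3, 4.5; 80.0: 13.7, 5.2; 90.0: 14.3, 5.7
- summer (time / s: left-handed product / %, right-handed product / %): 12.0: 2.5, 0.9; 25.0: 5.6, 1.9; 40.0: 8.4, 2.6; 50.0: 9.8, 3.4; 60.0: 10.7, 4.0; 80.0: 13.7, 5.0; 90.0: 15.2, 5.7
- spring (time / s: left-handed product / %, right-handed product / %): 10.0: 4.9, 2.0; 15.0: 6.8, 2.0; 25.0: 10.2, 3.5; 50.0: 17.6, 6.7; 90.0: 26.0, 10.8

(each reading ± 0.3 percentage points)

- free catalyst is single-handed; left-handed substrate and right-handed substrate are mirror images of each other, charged as a racemate, each of them at the stated concentration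
- an excess is the difference of the two amounts in percent of their sum
- an excess is below zero if the other one leads

- left-handed product and right-handed product together, in percent of the left-handed substrate and right-handed substrate charged together, at 2.5 min
- excess of left-handed product over right-handed product in the product at 2.5 min
- whether the exchange between left-handed substrate and right-handed substrate keeps pace with the reaction: how far the product's excess at 2.5 min gets from its value without exchange to its value with instant exchange (above 80% keeps pace, below 20% hardly takes part, else lags behind)

The flask holds both substrates, partner, free catalyst and racemization catalyst, and you come at 2.5 min. Do not top up the racemization catalyst. The noon and summer runs hold 6.7 mM and 15 mM of it, yet at 80.0 s both read 13.7% left-handed product. So I let each substrate fade on its own, like a first-order lag. At 90.0 s those two runs give the left-handed substrate a time constant of 4.29 min, and the right-handed substrate is 3.02 times slower. In this flask at 2.5 min I expect 55.8% of the left-handed and 82.4% of the right-handed substrate to remain. That means 30.9% converted, with an excess of 43.1%. Partner is used as product forms, so I hold the conversion as a high figure. Instant exchange would hold the excess at 50.2%, and I expect less, so I say exchange hardly takes part.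

The forecast, a little lower on conversion, gives 30% and 43%, with exchange that hardly takes part: “This is plain kinetic resolution”. The flask gives 29.2% and 42.7%, and exchange hardly takes part, at 2.4% of the way.

    partner + free catalyst + right-handed substrate → free catalyst + right-handed product (k = 0.140 L² mol⁻² s⁻¹)
    left-handed substrate + racemization catalyst ⇌ right-handed substrate + racemization catalyst, rate k2*[racemization catalyst]*[left-handed substrate] forward; the back reaction follows from the equilibrium constant (k = 0.0700 L mol⁻¹ s⁻¹)
    partner ⇌ dormant form (K = 0.210, k = 0.00310 s⁻¹)
    partner + free catalyst + left-handed substrate → free catalyst + left-handed product (k = 0.410 L² mol⁻² s⁻¹)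
    partner + racemization catalyst → spent catalyst (k = 0.0210 L mol⁻¹ s⁻¹)

Exchange makes no difference to this flask's excess: its net turnover is 0.193%, run the other way, against 20.8% through the left-handed step. So the factor can be used again here, where the remaining shares 59% and 83% give 2.83. The largest single effect on this flask's excess is time: ten times as long takes it from 42.7% to 23.0%. The neighbour with 0.048 M of free catalyst converts 59.5%, its excess falls to 32.2%, and its remaining shares give 2.79.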